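Time is what these flasks trade in: they share their charges and are read at 5.0 min, and they differ in when the material goes in.

| setting | Tuesday's | Friday's | Thursday's | south | south-east | north | west | south-west |
|---|---|---|---|---|---|---|---|---|
| electrophile | 2 mM | 2 mM | 2 mM | 2.0 mM | 2.0 mM (fed, over 4.0 min) | 2.0 mM | 2.0 mM (fed, over 1.0 min) | 2.0 mM |
| free base | 6 mM | 6 mM | 6 mM | 6.00 mM (in portions, 2, over 4.0 min) | 6.00 mM | 6.00 mM | 6.00 mM | 6.00 mM (fed, over 4.0 min) |
| protonated nucleophile | 3 mM | 4.2 mM | 6.6 mM | 3.00 mM | 3.00 mM | 3.00 mM | 3.00 mM | 3.00 mM |
| remark | run made earlier | run made earlier | run made earlier | first portion at the start, last at 4.0 min | all else is in the flask from the start; the feed brings no volume worth counting | everything together at the start | all else is in the flask from the start; the feed brings no volume worth counting | all else is in the flask from the start; the feed brings no volume worth counting |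
| time |  |  |  | 5.0 min | 5.0 min | 5.0 min | 5.0 min | 5.0 min |

| run | time / min | target / % | electrophile / % |
|---|---|---|---|
| Tuesday's | 1.33 | 47.7 | 37.4 |
| Tuesday's | 2.50 | 63.0 | 25.7 |
| Tuesday's | 4.00 | 74.3 | 18.7 |
| Tuesday's | 5.00 | 79.1 | 13.3 |
| Friday's | 0.833 | 44.8 | 42.6 |
| Friday's | 2.00 | 66.4 | 22.5 |
| Friday's | 4.00 | 82.8 | 10.8 |
| Friday's | 6.00 | 90.3 | 6.8 |
| Thursday's | 0.500 | 39.5 | 50.2 |
| Thursday's | 1.00 | 56.8 | 30.4 |
| Thursday's | 2.50 | 79.2 | 14.0 |
| Thursday's | 6.00 | 95.0 | 3.5 |

(standard deviation of a reading: 0.5 percentage points)
- the analysis behind the earlier runs scatters by 0.5 percentage points, standard deviation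
- the flask that comes out highest in amount of target, in percent of the electrophile charged, or "all alike" when all lie within 1.5 percentage points (south / south-east / north / west / south-west / all alike)
- target at the end, in percent of the electrophile charged, south
- target at the end, in percent of the electrophile charged, south-east
- target at the end, in percent of the electrophile charged, north
- target at the end, in percent of the electrophile charged, west
- target at the end, in percent of the electrophile charged, south-west

Which curve do you trust? Tuesday's, since it has north's charges, with [protonated nucleophile] at 3 mM and the electrophile as limiting reagent. It reads 79.1% target at 5.00 min.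

And a steady feed? Solve it at both ends. In south-east the first drop has 5.0 min in the flask and the last has 1.00 min, so with a steady rate between them the midpoint is 3.00 min. That is the mean age, the reading time less half the dosing time. West has 4.50 min. Reading between Tuesday's points gives west 76.7% and south-east 66.8%.

But the curve bends. Yes, so I take that south-east figure as a rough ceiling, an estimate and no bound: old drops gain less than young drops lose. The straight chord between the ends is my rough floor, 57.5%, with the youngest drop scaled from Tuesday's first reading.

South and south-west? Their base has the same mean age, so I say 66.8% again, but loosely: their electrophile is in the flask from the start.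

Winner? North, where each charge has the mean age 5.0 min, above the 4.50 min and 3.00 min of the fed charges.

The forecast also names north: “earliest full charging wins”. It gives north 79%, west 77%, south-east 60%, south 63% and south-west 62%. We part on south and south-west, where I stand higher.

The flasks give north 79.3%, west 76.9%, south-east 64.9%, south 69.1% and south-west 69.2%, so north comes out highest.

    electrophile + nucleophile → acid set free + target (k = 4.84 M⁻¹ s⁻¹)
    nucleophile + acid set free ⇌ protonated nucleophile, settled at all times (K = 12000 M⁻¹)
    acid set free + free base ⇌ salt of the base, settled at all times (K = 69900 M⁻¹)
    electrophile + acid set free → side product (k = 1.27 M⁻¹ s⁻¹)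
    electrophile ⇌ dormant form (K = 0.350, k = 0.00728 s⁻¹)

West lands near its mean-age figure of 76.7%, south-east lies between 57.5% and 66.8%, and south and south-west stand above 66.8%. North read at 3.0 min, the mean age of the slow flasks, holds 67.6% target, 12 percentage points below its own end value. In north, half of the target step's turnover up to 5.0 min is done by 0.945 min, well inside that mean age. In north, the nucleophile's half-life by that step stretches from 2.6 min at 0.945 min to 8.3 min at 5.00 min.

(The runs are simulated for an exercise.)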